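## Analysis of the target

Target 21 is a bicyclo[3.2.1]oct-2-en-8-one. A cyclohexene ring (C1, C2, C3, C4, C5, C8) and a cyclopentanone ring (C1, C7, C6, C5, C8) share the C1–C8–C5 unit. Five stereocentres are contiguous: the quaternary bridgeheads C1 (allyl) and C5 (methoxy), C6 (aryl, endo, pointing toward the three-carbon bridge), C7 (methyl, exo, pointing toward C8 and trans to the aryl group) and the C4 carbinol. The C4 hydroxyl lies on the face of the C6–C7 bridge, syn to the aryl group. The sensitive groups are the C4 hydroxyl/C8 ketone pair (an aldol across quaternary C5, open to retro-aldol cleavage under base), the C2=C3 methyl enol ether next to a free carbinol (acid), the free phenol and the terminal alkene. The synthesis is hard because both bridgeheads are quaternary, both flank the C8 ketone and neither can be reached by enolate chemistry; in addition the aryl/methyl pair must be trans with a fixed endo/exo sense and C3, C4 and C5 are all oxygenated. The strategy rests on C3: it is a single oxygenated carbon between vinylic C2 and oxygenated C4. If C3 is taken out, C2 and C4 become the two carbons of an enol ether double bond in a bicyclo[2.2.1]hept-2-en-7-one, which is the retron of a Diels–Alder reaction between a cyclopentadienone and an (E)-propenylarene.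

## Retrosynthetic reasoning

21 from 20: only the O–Si bond at C4 is cut. The silyl ether is kept to the last step because it blocks retro-aldol cleavage of C4–C5 in the alkoxide step before it. Its removal must use a buffered fluoride source so that neither the aldol nor the enol ether of 21 is harmed.

20 from 19: the C3–O bond is cut, and the methoxy group is traced back to the C3 bromide. The exchange is placed after the reduction of C4, because while C4 and C8 are both carbonyls the quaternary C5 sits inside a non-enolisable 1,3-diketone that any alkoxide would open by retro-Claisen cleavage. In 19 only the hindered, non-enolisable C8 ketone remains. The forward reaction must substitute a vinylic bromide that cannot react by addition–elimination, so copper catalysis is needed; the aryl silyl ether cannot survive the alkoxide and is allowed to fall off there.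

19 from 18 from 17: the O–Si bond and then the C4–H bond are cut. The forward reduction must choose the C4 carbonyl over C8 and deliver hydride from the C8 face. Doing it on the α-bromo enone helps on both counts, since this carbonyl is the more electrophilic and the less hindered one, and the endo aryl group covers the other face.

17 from 14 and 15: the bonds C2–C3 and C3–C4 are cut and C3 is removed as the carbene carbon supplied by 15. This is the disconnection that simplifies most: the six-membered enone ring contracts to the five-membered enol ether ring of 14 and the C3 heteroatom becomes a leaving group on the carbene. The forward step passes through cyclopropane 16 and must insert C3 only between C2 and C4, which the fixed position of the enol ether ensures.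

14 from 13 from 12: the O–Si bond of the enol ether is cut, then the racemate is separated. The ketone of 13 can enolise only toward the CH2 group, because its other neighbour is the quaternary methoxy bridgehead, so 14 forms as a single regioisomer. No catalyst is known to control the faces of a transient cyclopentadienone, so the racemic dione 12 is resolved; nothing downstream can racemise.

12 from 9 and 10 through 11: the bonds C1–C7 and C5–C6 are cut. This Diels–Alder disconnection gives both bridgehead quaternary carbons and the trans aryl/methyl pair from flat, achiral partners in one suprafacial event. The forward reaction must join the allyl-bearing terminus of 10 to the methyl-bearing carbon of 9, place the aryl group endo and keep the (E)-geometry. Adduct 11 is hydrolysed directly to 12.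

10 from 7, 7 from 5 and 6, 5 from 4, 4 from 3, 3 from 2, 2 from 1, and 9 from 8: the dienone is released by 1,2-elimination of methanol from ketal 7. A free 1,3-diketone at this stage would offer two competing enolisable oxygens, and the wrong enol derivative would place hydrogen, not allyl, on a diene terminus. The ketal in 4 has three roles: it removes the acidic 1,3-dicarbonyl C–H, it leaves one free enone carbonyl so that iodination and allylation (5, then 7 with 6) occur next to the future C8, and it becomes the leaving group that fixes the enol ether position in 10. The methoxy group comes from O–H insertion of the diazo compound 2, made from 1.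

## Alternatives that were turned down

Alternative 1: The C1–C7 bond is disconnected. In the forward direction a silyl triflate would ionise the C3 ketal of cyclobutanol A1 to a methoxy-stabilised C1–C2–C3 allyl cation, and C7 would shift from the carbinol carbon C8 to C1 (semipinacol ring expansion). That one event makes quaternary C1, the cyclopentanone ring and the C8 carbonyl, and leaves the C2=C3 methyl enol ether as in 21; the product A2 is the bis-silyl ether of 21. In its favour, the oxidation pattern at C3, C4 and C8 arrives without any halide-to-methoxide exchange, and only desilylation follows; on the length of the endgame it is clearly stronger than the chosen route, which needs four steps after its key step. Against it, A1 is as hard to make as 21: a cis-fused bicyclo[4.2.0]octene with five stereocentres, two of them fully substituted ring-fusion carbons. The obvious access, a [2+2] photocycloaddition of 9 to a cyclohexadienone enol derivative, runs through a triplet 1,4-diradical that can lose the (E)-geometry and gives regioisomers. In the shift itself two cyclobutane bonds (C8–C7 and C8–C5) compete, and the ketal must ionise next to a silyloxy-bearing carbon. The chosen strategy offers instead a concerted cycloaddition that sets the trans aryl/methyl pair and both bridgeheads at once from simple achiral pieces.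

Alternative 2: The C5–C6 bond is disconnected. In the forward direction acid would ionise the benzylic C–O bond of hydrobenzofuranone A3, and the benzylic cation at C6 would be recaptured by C5, the central carbon of the freed 1,3-dicarbonyl enol, to give enedione A4. In its favour, the step is short and biomimetic, and A4 already carries the C3 and C5 methoxy groups and the allyl group, so only reduction of C4 and desilylation remain. It needs no vinyl halide exchange and no alkoxide step near the 1,3-diketone; on step economy after the key step it is the strongest of the three and stronger than the chosen route. Against it, the reaction is an equilibrium between O-recapture (A3 and its C6 epimer) and C-recapture, so the outcome is set by thermodynamics and not by design, and the C6 configuration is set by a free benzylic cation. A3 itself, with a quaternary allyl-bearing ring-fusion carbon beside two further stereocentres, must first be made as one enantiomer, and oxidative phenol–propenylarene couplings to such systems give racemic regioisomer mixtures. The chosen strategy offers kinetic control of all four ring stereocentres and a C3 bromide that keeps the C3 substituent open.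

Alternative 3: The C1–C2 bond is disconnected. In the forward direction LiN(i-Pr)2 would form the two enolates of keto-cyclopentanone A5 (at C1 and at the methyl group C2), and Fe(acac)3 would couple them oxidatively to close the six-membered ring and create quaternary C1, giving A6. In its favour, the hardest quaternary centre and the bridged ring come from one C–C bond formation on a monocyclic precursor, with the C4 oxygen and its configuration already in place and no strained intermediate before the coupling. Against it, A5 needs four contiguous stereocentres on a cyclopentanone, one of them the quaternary C5, which is a long synthesis in itself. Its α-silyloxy ketone has a second acidic site at C4, so enolate equilibration could epimerise C4 or couple C4 instead of C2 to C1. A6 also stops at a C3 ketone with a C2 methylene, so the C2=C3 methyl enol ether would still have to be made by regioselective O-methylation of an unsymmetrical ketone beside the base-labile C4/C8 aldol. The chosen strategy is comparable in length overall but builds ring and stereocentres in one cycloaddition and places its risk in a ring expansion whose regiochemistry is fixed by structure.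

Key step: step 10

Remarks on the chemistry:
- Ar stands for 4-(tert-butyldimethylsilyloxy)-3-methoxyphenyl. In the discussion the locants C1–C8 of the bicyclo[3.2.1]octane core are used; systematic names carry their own locants.
- Assumption: sodium methoxide in step 13 also cleaves the aryl silyl ether, so 20 is written as the free phenol.
- Assumption: isoeugenol 8 is used as the pure (E)-isomer.

## Route

Step 1
Reactants: 1 cyclopent-4-ene-1,3-dione
Product: 2 2-diazocyclopent-4-ene-1,3-dione
Conditions: 4-acetamidobenzenesulfonyl azide, Et3N, MeCN, 0 °C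
Reagents that add atoms: 4-acetamidobenzenesulfonyl azide, CC(=O)Nc1ccc(cc1)S(=O)(=O)N=[N+]=[N-]
Why: Regitz diazo transfer to the doubly activated C2 methylene, which an amine deprotonates easily; the enedione alkene is not involved.

Step 2
Reactants: 2 2-diazocyclopent-4-ene-1,3-dione
Product: 3 2-methoxycyclopent-4-ene-1,3-dione
Conditions: Rh2(OAc)4 (1 mol %), MeOH (10 equiv), 1,2-dichloroethane, 60 °C
Reagents that add atoms: methanol, CO
Why: Rhodium carbenoid O–H insertion, a known reaction of cyclic 2-diazo-1,3-diones with alcohols; the carbenoid is trapped by methanol faster than it rearranges.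

Step 3
Reactants: 3 2-methoxycyclopent-4-ene-1,3-dione
Product: 4 rac-4,4,5-trimethoxycyclopent-2-en-1-one
Conditions: HC(OMe)3, MeOH, TsOH (cat.), 0 °C to rt
Reagents that add atoms: trimethyl orthoformate, COC(OC)OC; methanol, CO
Why: Acid-catalysed ketalisation; 3 is mirror-symmetric, so only one mono-ketal can form, and the second carbonyl is then an ordinary, deactivated enone next to a quaternary carbon. The ketal removes the acidic 1,3-dicarbonyl C–H and differentiates the two carbonyls.

Step 4
Reactants: 4 rac-4,4,5-trimethoxycyclopent-2-en-1-one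
Product: 5 rac-2-iodo-4,4,5-trimethoxycyclopent-2-en-1-one
Conditions: I2, pyridine, CH2Cl2, 0 °C to rt
Reagents that add atoms: iodine, II
Why: Johnson α-iodination of an enone (pyridine conjugate addition, iodination of the enolate, elimination); iodine can only enter α to the one free carbonyl.

Step 5
Reactants: 5 rac-2-iodo-4,4,5-trimethoxycyclopent-2-en-1-one; 6 allyltributylstannane
Product: 7 rac-2-allyl-4,4,5-trimethoxycyclopent-2-en-1-one
Conditions: Pd2(dba)3 (2.5 mol %), AsPh3 (10 mol %), CuI (10 mol %), NMP, rt
Reagents that add atoms: none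
Why: Stille coupling of an α-iodoenone with an allylstannane under mild arsine/copper-accelerated conditions, which should keep the skipped diene from moving into conjugation. The allyl group now sits on the carbon next to the free carbonyl, the future C1 next to C8.

Step 6
Reactants: 8 (E)-isoeugenol
Product: 9 tert-butyl{2-methoxy-4-[(E)-prop-1-en-1-yl]phenoxy}dimethylsilane
Conditions: TBSCl, imidazole, DMF, rt
Reagents that add atoms: tert-butyldimethylsilyl chloride, CC(C)(C)[Si](C)(C)Cl
Why: Standard phenol silylation; the silyl ether keeps the styrene electron-rich and protects the phenol from the silyl triflate and carbene steps.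

Step 7
Reactants: 7 rac-2-allyl-4,4,5-trimethoxycyclopent-2-en-1-one; 9 tert-butyl{2-methoxy-4-[(E)-prop-1-en-1-yl]phenoxy}dimethylsilane
Product: 12 rac-(1R,4S,5R,6S)-4-allyl-6-Ar-1-methoxy-5-methylbicyclo[2.2.1]heptane-2,7-dione, via cyclopentadienone 10 (not isolated), via enol ether adduct 11 (not isolated)
Conditions: 9 (3 equiv), TMSOTf (1.05 equiv), 2,6-lutidine, CH2Cl2, −40 °C to rt; then 1 M HCl, THF, rt
Reagents that add atoms: water, O
Why: The silyl triflate ionises the allylic ketal and the base removes the acidified neighbouring C–H (ketal-to-enol-ether elimination, the 1,2-elimination from a 4-substituted cyclopentenone by which cyclopentadienones are liberated), so 10 forms with its enol ether oxygen fixed by the position of the ketal. The antiaromatic dienone is trapped by excess electron-rich 9 in an inverse-electron-demand Diels–Alder reaction: the nucleophilic CHMe carbon bonds to the allyl-bearing terminus, the benzylic carbon bonds to the methoxy-bearing (enol ether) terminus, the aryl group goes endo by secondary overlap and the (E)-geometry places the methyl group exo, which sets all four ring stereocentres in the relative sense. Aqueous acid then hydrolyses the strained methyl enol ether of 11 to the ketone.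

Step 8
Reactants: 12 rac-(1R,4S,5R,6S)-4-allyl-6-Ar-1-methoxy-5-methylbicyclo[2.2.1]heptane-2,7-dione
Product: 13 (1R,4S,5R,6S)-4-allyl-6-Ar-1-methoxy-5-methylbicyclo[2.2.1]heptane-2,7-dione
Conditions: preparative HPLC on amylose tris(3,5-dimethylphenylcarbamate), hexane/i-PrOH, rt
Reagents that add atoms: none
Why: Resolution by chromatography on a chiral stationary phase; no bond is changed and no later step can racemise the four stereocentres. The absolute configuration should be confirmed on bromide 17 by anomalous-dispersion X-ray analysis.

Step 9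
Reactants: 13 (1R,4S,5R,6S)-4-allyl-6-Ar-1-methoxy-5-methylbicyclo[2.2.1]heptane-2,7-dione
Product: 14 (1R,4R,5R,6S)-4-allyl-6-Ar-1-methoxy-5-methyl-2-(trimethylsilyloxy)bicyclo[2.2.1]hept-2-en-7-one
Conditions: TMSOTf, Et3N, CH2Cl2, 0 °C; pentane extraction, used crude
Reagents that add atoms: trimethylsilyl trifluoromethanesulfonate, C[Si](C)(C)OS(=O)(=O)C(F)(F)F
Why: Soft enolisation and O-silylation; only the CH2 group carries α-hydrogens (the other α-carbon is the quaternary methoxy bridgehead and the bridging ketone has none), so a single silyl enol ether forms.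

Step 10
Reactants: 14 (1R,4R,5R,6S)-4-allyl-6-Ar-1-methoxy-5-methyl-2-(trimethylsilyloxy)bicyclo[2.2.1]hept-2-en-7-one; 15 bromoform
Product: 17 (1R,5S,6S,7R)-1-allyl-3-bromo-6-Ar-5-methoxy-7-methylbicyclo[3.2.1]oct-2-ene-4,8-dione, via dibromocyclopropane 16 (not isolated)
Conditions: KOt-Bu (2 equiv), pentane, −30 to 0 °C
Reagents that add atoms: none
Why: Bromoform 15 and KOt-Bu give dibromocarbene by α-elimination, and this electrophilic singlet carbene adds in a concerted cheletropic [2+1] fashion (non-linear approach) to the most electron-rich alkene of 14, the silyl enol ether, and not to the monosubstituted allyl alkene. Addition occurs on the exo face, syn to the carbonyl bridge, because the endo face is covered by the C6 aryl group; this closes the three-membered ring of 16. In 16 the bromine that points toward the carbonyl bridge is cis to the two norbornane ring bonds, so its ionisation is coupled to the disrotatory, inward 2π-electrocyclic opening of the cyclopropane (Woodward–Hoffmann–DePuy rule), as in the spontaneous rearrangement of exo-dihalocarbene adducts of norbornene. The opening cuts the former enol ether C–C bond, so the carbene carbon is inserted as C3 between C2 and C4 and the five-membered ring becomes the six-membered enone ring, driven by relief of cyclopropane and norbornane strain and by oxygen stabilisation of the 2-bromoallyl cation. Loss of the silyl group from the resulting oxocarbenium ion to bromide or tert-butoxide gives the C4 carbonyl and leaves bromine on C3. The closest known reaction is the dihalocarbene ring expansion of silyl enol ethers to 2-halo-2-enones. No lasting stereocentre is created (the two cyclopropane centres of 16 are set by the exo approach and destroyed again), and C1, C5, C6 and C7 are untouched. The step needs chemoselectivity, which the nucleophilicity of the enol ether secures, and regiocontrol, which is secured because the ketone of 13 can enolise only away from the quaternary bridgehead.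

Step 11
Reactants: 17 (1R,5S,6S,7R)-1-allyl-3-bromo-6-Ar-5-methoxy-7-methylbicyclo[3.2.1]oct-2-ene-4,8-dione
Product: 18 (1R,4R,5R,6S,7R)-1-allyl-3-bromo-4-hydroxy-6-Ar-5-methoxy-7-methylbicyclo[3.2.1]oct-2-en-8-one
Conditions: NaBH4, CeCl3·7H2O, MeOH, −78 °C
Reagents that add atoms: none
Why: Luche 1,2-reduction; the α-bromo enone carbonyl is more electrophilic and less hindered than the C8 ketone, which is flanked by two quaternary carbons. Hydride arrives from the C8 face because the endo aryl group on C6 covers the other face, which puts the hydroxyl on the side of the C6–C7 bridge as in 21. Reducing C4 here also removes the retro-Claisen-prone 1,3-diketone before any alkoxide is used.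

Step 12
Reactants: 18 (1R,4R,5R,6S,7R)-1-allyl-3-bromo-4-hydroxy-6-Ar-5-methoxy-7-methylbicyclo[3.2.1]oct-2-en-8-one
Product: 19 (1R,4R,5R,6S,7R)-1-allyl-3-bromo-4-(tert-butyldimethylsilyloxy)-6-Ar-5-methoxy-7-methylbicyclo[3.2.1]oct-2-en-8-one
Conditions: TBSOTf, 2,6-lutidine, CH2Cl2, 0 °C
Reagents that add atoms: tert-butyldimethylsilyl trifluoromethanesulfonate, CC(C)(C)[Si](C)(C)OS(=O)(=O)C(F)(F)F
Why: Silylation of a hindered secondary alcohol with a silyl triflate; the ether masks the aldol hydroxyl so that alkoxide in the next step cannot trigger retro-aldol cleavage of C4–C5.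

Step 13
Reactants: 19 (1R,4R,5R,6S,7R)-1-allyl-3-bromo-4-(tert-butyldimethylsilyloxy)-6-Ar-5-methoxy-7-methylbicyclo[3.2.1]oct-2-en-8-one
Product: 20 (1R,4S,5R,6S,7R)-1-allyl-4-(tert-butyldimethylsilyloxy)-6-(4-hydroxy-3-methoxyphenyl)-3,5-dimethoxy-7-methylbicyclo[3.2.1]oct-2-en-8-one
Conditions: NaOMe (excess), CuBr (20 mol %), MeOH/NMP, 110 °C; aq. NH4Cl work-up
Reagents that add atoms: sodium methoxide, [Na+].[O-]C
Why: Copper-catalysed Ullmann-type substitution of an unactivated alkenyl bromide by sodium methoxide, a known way to methyl vinyl ethers. The bridged ring excludes elimination to an alkyne or allene, the C8 ketone is non-enolisable and has no β-carbonyl left, and the C4 silyl ether blocks retro-aldol cleavage. Methoxide also cleaves the aryl silyl ether, and the phenoxide is protonated on work-up.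

Step 14
Reactants: 20 (1R,4S,5R,6S,7R)-1-allyl-4-(tert-butyldimethylsilyloxy)-6-(4-hydroxy-3-methoxyphenyl)-3,5-dimethoxy-7-methylbicyclo[3.2.1]oct-2-en-8-one
Product: 21 (1R,4S,5R,6S,7R)-1-allyl-4-hydroxy-6-(4-hydroxy-3-methoxyphenyl)-3,5-dimethoxy-7-methylbicyclo[3.2.1]oct-2-en-8-one
Conditions: TBAF, AcOH (1:1), THF, 0 °C to rt
Reagents that add atoms: none
Why: Fluoride cleavage of the remaining silyl ether; buffering with acetic acid should keep the β-hydroxy ketone from retro-aldol cleavage and the enol ether from hydrolysis.

## Compound list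

1 | cyclopent-4-ene-1,3-dione | O=C1C=CC(=O)C1 | starting material
2 | 2-diazocyclopent-4-ene-1,3-dione | O=C1C=CC(=O)C1=[N+]=[N-] | intermediate
3 | 2-methoxycyclopent-4-ene-1,3-dione | COC1C(=O)C=CC1=O | intermediate
4 | rac-4,4,5-trimethoxycyclopent-2-en-1-one | COC1C(=O)C=CC1(OC)OC | intermediate
5 | rac-2-iodo-4,4,5-trimethoxycyclopent-2-en-1-one | COC1C(=O)C(I)=CC1(OC)OC | intermediate
6 | allyltributylstannane | C=CC[Sn](CCCC)(CCCC)CCCC | starting material
7 | rac-2-allyl-4,4,5-trimethoxycyclopent-2-en-1-one | C=CCC1=CC(OC)(OC)C(OC)C1=O | intermediate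
8 | (E)-isoeugenol | C/C=C/c1ccc(O)c(OC)c1 | starting material
9 | tert-butyl{2-methoxy-4-[(E)-prop-1-en-1-yl]phenoxy}dimethylsilane | C/C=C/c1ccc(O[Si](C)(C)C(C)(C)C)c(OC)c1 | intermediate
10 | 2-allyl-4,5-dimethoxycyclopenta-2,4-dien-1-one (not isolated) | C=CCC1=CC(OC)=C(OC)C1=O | intermediate
11 | rac-(1R,4R,5R,6S)-4-allyl-6-Ar-1,2-dimethoxy-5-methylbicyclo[2.2.1]hept-2-en-7-one, aryl endo, methyl exo (not isolated; racemate, one enantiomer drawn) | C=CC[C@@]12C=C(OC)[C@@](OC)(C1=O)[C@H](c1ccc(O[Si](C)(C)C(C)(C)C)c(OC)c1)[C@H]2C | intermediate
12 | rac-(1R,4S,5R,6S)-4-allyl-6-Ar-1-methoxy-5-methylbicyclo[2.2.1]heptane-2,7-dione, aryl endo, methyl exo (racemate, one enantiomer drawn) | C=CC[C@@]12CC(=O)[C@@](OC)(C1=O)[C@H](c1ccc(O[Si](C)(C)C(C)(C)C)c(OC)c1)[C@H]2C | intermediate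
13 | (1R,4S,5R,6S)-4-allyl-6-Ar-1-methoxy-5-methylbicyclo[2.2.1]heptane-2,7-dione (single enantiomer) | C=CC[C@@]12CC(=O)[C@@](OC)(C1=O)[C@H](c1ccc(O[Si](C)(C)C(C)(C)C)c(OC)c1)[C@H]2C | intermediate
14 | (1R,4R,5R,6S)-4-allyl-6-Ar-1-methoxy-5-methyl-2-(trimethylsilyloxy)bicyclo[2.2.1]hept-2-en-7-one | C=CC[C@@]12C=C(O[Si](C)(C)C)[C@@](OC)(C1=O)[C@H](c1ccc(O[Si](C)(C)C(C)(C)C)c(OC)c1)[C@H]2C | intermediate
15 | bromoform | BrC(Br)Br | starting material
16 | 5-allyl-3,3-dibromo-7-Ar-1-methoxy-6-methyl-2-(trimethylsilyloxy)tricyclo[3.2.1.0(2,4)]octan-8-one, cyclopropane on the exo face (not isolated) | C=CC[C@@]12[C@H]3C(Br)(Br)[C@@]3(O[Si](C)(C)C)[C@@](OC)(C1=O)[C@H](c1ccc(O[Si](C)(C)C(C)(C)C)c(OC)c1)[C@H]2C | intermediate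
17 | (1R,5S,6S,7R)-1-allyl-3-bromo-6-Ar-5-methoxy-7-methylbicyclo[3.2.1]oct-2-ene-4,8-dione | C=CC[C@@]12C=C(Br)C(=O)[C@@](OC)(C1=O)[C@H](c1ccc(O[Si](C)(C)C(C)(C)C)c(OC)c1)[C@H]2C | intermediate
18 | (1R,4R,5R,6S,7R)-1-allyl-3-bromo-4-hydroxy-6-Ar-5-methoxy-7-methylbicyclo[3.2.1]oct-2-en-8-one | C=CC[C@@]12C=C(Br)[C@H](O)[C@@](OC)(C1=O)[C@H](c1ccc(O[Si](C)(C)C(C)(C)C)c(OC)c1)[C@H]2C | intermediate
19 | (1R,4R,5R,6S,7R)-1-allyl-3-bromo-4-(tert-butyldimethylsilyloxy)-6-Ar-5-methoxy-7-methylbicyclo[3.2.1]oct-2-en-8-one | C=CC[C@@]12C=C(Br)[C@H](O[Si](C)(C)C(C)(C)C)[C@@](OC)(C1=O)[C@H](c1ccc(O[Si](C)(C)C(C)(C)C)c(OC)c1)[C@H]2C | intermediate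
20 | (1R,4S,5R,6S,7R)-1-allyl-4-(tert-butyldimethylsilyloxy)-6-(4-hydroxy-3-methoxyphenyl)-3,5-dimethoxy-7-methylbicyclo[3.2.1]oct-2-en-8-one | C=CC[C@@]12C=C(OC)[C@H](O[Si](C)(C)C(C)(C)C)[C@@](OC)(C1=O)[C@H](c1ccc(O)c(OC)c1)[C@H]2C | intermediate
21 | (1R,4S,5R,6S,7R)-1-allyl-4-hydroxy-6-(4-hydroxy-3-methoxyphenyl)-3,5-dimethoxy-7-methylbicyclo[3.2.1]oct-2-en-8-one | C=CC[C@@]12C=C(OC)[C@H](O)[C@@](OC)(C1=O)[C@H](c1ccc(O)c(OC)c1)[C@H]2C | target

## Step count and least certain steps

Total step count: 14. Longest linear sequence: 13 steps (steps 1–5 and 7–14, from 1 to 21); step 6 is a one-step side branch.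

Step 10 (key step). The most likely failures are base-induced loss of the trimethylsilyl group from 14 before the carbene arrives, and retro-Claisen opening of the strained 1,3-diketone of 14 or 17 by tert-butoxide; cyclopropanation of the terminal alkene is a lesser concern. The fallback sets out from 14 and avoids both base and carbene halogens. Cyclopropanation with Et2Zn/CH2I2 should give the exo-fused (1R,4R,5R,6S)-derived trimethylsilyloxycyclopropane F1. FeCl3 in DMF should open its internal bond oxidatively to the ring-expanded 2-chloro-bicyclo[3.2.1]octane-4,8-dione F2, and Et3N should eliminate HCl to the enedione F3. I2/pyridine should then give the 3-iodo enedione F4. F4 is carried under the conditions of steps 11, 12 and 13 through the iodo alcohol F5 and its tert-butyldimethylsilyl ether F6, and the copper-catalysed methoxylation of F6 returns to the route at 20.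

Step 7. Three processes may interfere: dimerisation of 10 instead of cycloaddition, a base-mediated prototropic shift of its doubly allylic CH2 group into an exocyclic diene, and addition with the wrong orientation or with the aryl group exo. The fallback sets out from 7 and changes the way the dienone is made. Aqueous acid should hydrolyse the ketal to 4-allyl-2-methoxycyclopent-4-ene-1,3-dione F7. Treatment with TIPSOTf/Et3N at −78 °C in the presence of 9 should silylate the carbonyl oxygen remote from the allyl-bearing carbon for steric reasons and give 2-allyl-5-methoxy-4-(triisopropylsilyloxy)cyclopenta-2,4-dien-1-one F8, trapped as the triisopropylsilyl enol ether adduct F9. Hydrolysis of F9 with 1 M HCl in THF returns to the route at 12.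

Step 13. The substitution may be slow at the hindered alkenyl bromide next to the silyloxy carbon; prolonged heating could strip the C4 silyl ether and open the aldol, and the liberated phenoxide could compete as a nucleophile. The fallback sets out from 19 and avoids alkoxide. Borylation with Pd(dppf)Cl2, B2pin2 and KOAc in dioxane should give the alkenyl pinacol boronate F10. Chan–Lam etherification with Cu(OAc)2, Et3N and methanol in air at room temperature should give the bis-silyl ether F11, and desilylation with excess TBAF/AcOH as in step 14 returns to the route at 21.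

Step 11. Chemoselectivity may be poor if the strained C8 ketone is reduced alongside C4. The fallback sets out from 17. Excess NaBH4 should give the 4,8-diol F12; TBSOTf/2,6-lutidine at −78 °C should silylate only the less hindered allylic C4 hydroxyl to give F13; and Dess–Martin periodinane should reoxidise C8, returning to the route at 19.

## Further compounds

F1 | step 10 | 5-allyl-7-Ar-1-methoxy-6-methyl-2-(trimethylsilyloxy)tricyclo[3.2.1.0(2,4)]octan-8-one, cyclopropane exo | C=CC[C@@]12[C@H]3C[C@@]3(O[Si](C)(C)C)[C@@](OC)(C1=O)[C@H](c1ccc(O[Si](C)(C)C(C)(C)C)c(OC)c1)[C@H]2C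
F2 | step 10 | (1S,5R,6S,7R)-1-allyl-2-chloro-6-Ar-5-methoxy-7-methylbicyclo[3.2.1]octane-4,8-dione, C2 configuration not defined | C=CC[C@@]12C(Cl)CC(=O)[C@@](OC)(C1=O)[C@H](c1ccc(O[Si](C)(C)C(C)(C)C)c(OC)c1)[C@H]2C
F3 | step 10 | 1-allyl-6-Ar-5-methoxy-7-methylbicyclo[3.2.1]oct-2-ene-4,8-dione | C=CC[C@@]12C=CC(=O)[C@@](OC)(C1=O)[C@H](c1ccc(O[Si](C)(C)C(C)(C)C)c(OC)c1)[C@H]2C
F4 | step 10 | 1-allyl-3-iodo-6-Ar-5-methoxy-7-methylbicyclo[3.2.1]oct-2-ene-4,8-dione | C=CC[C@@]12C=C(I)C(=O)[C@@](OC)(C1=O)[C@H](c1ccc(O[Si](C)(C)C(C)(C)C)c(OC)c1)[C@H]2C
F5 | step 10 | 1-allyl-4-hydroxy-3-iodo-6-Ar-5-methoxy-7-methylbicyclo[3.2.1]oct-2-en-8-one, hydroxyl syn to the C6–C7 bridge | C=CC[C@@]12C=C(I)[C@H](O)[C@@](OC)(C1=O)[C@H](c1ccc(O[Si](C)(C)C(C)(C)C)c(OC)c1)[C@H]2C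
F6 | step 10 | 1-allyl-4-(tert-butyldimethylsilyloxy)-3-iodo-6-Ar-5-methoxy-7-methylbicyclo[3.2.1]oct-2-en-8-one | C=CC[C@@]12C=C(I)[C@H](O[Si](C)(C)C(C)(C)C)[C@@](OC)(C1=O)[C@H](c1ccc(O[Si](C)(C)C(C)(C)C)c(OC)c1)[C@H]2C
F7 | step 7 | 4-allyl-2-methoxycyclopent-4-ene-1,3-dione | C=CCC1=CC(=O)C(OC)C1=O
F8 | step 7 | 2-allyl-5-methoxy-4-(triisopropylsilyloxy)cyclopenta-2,4-dien-1-one | C=CCC1=CC(O[Si](C(C)C)(C(C)C)C(C)C)=C(OC)C1=O
F9 | step 7 | rac-(1R,4R,5R,6S)-4-allyl-6-Ar-1-methoxy-5-methyl-2-(triisopropylsilyloxy)bicyclo[2.2.1]hept-2-en-7-one (racemate, one enantiomer drawn) | C=CC[C@@]12C=C(O[Si](C(C)C)(C(C)C)C(C)C)[C@@](OC)(C1=O)[C@H](c1ccc(O[Si](C)(C)C(C)(C)C)c(OC)c1)[C@H]2C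
F10 | step 13 | 1-allyl-4-(tert-butyldimethylsilyloxy)-6-Ar-5-methoxy-7-methyl-3-(4,4,5,5-tetramethyl-1,3,2-dioxaborolan-2-yl)bicyclo[3.2.1]oct-2-en-8-one | C=CC[C@@]12C=C(B3OC(C)(C)C(C)(C)O3)[C@H](O[Si](C)(C)C(C)(C)C)[C@@](OC)(C1=O)[C@H](c1ccc(O[Si](C)(C)C(C)(C)C)c(OC)c1)[C@H]2C
F11 | step 13 | (1R,4S,5R,6S,7R)-1-allyl-4-(tert-butyldimethylsilyloxy)-6-Ar-3,5-dimethoxy-7-methylbicyclo[3.2.1]oct-2-en-8-one | C=CC[C@@]12C=C(OC)[C@H](O[Si](C)(C)C(C)(C)C)[C@@](OC)(C1=O)[C@H](c1ccc(O[Si](C)(C)C(C)(C)C)c(OC)c1)[C@H]2C
F12 | step 11 | 1-allyl-3-bromo-6-Ar-5-methoxy-7-methylbicyclo[3.2.1]oct-2-ene-4,8-diol, C8 configuration not defined | C=CC[C@@]12C=C(Br)[C@H](O)[C@@](OC)(C1O)[C@H](c1ccc(O[Si](C)(C)C(C)(C)C)c(OC)c1)[C@H]2C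
F13 | step 11 | 1-allyl-3-bromo-4-(tert-butyldimethylsilyloxy)-6-Ar-5-methoxy-7-methylbicyclo[3.2.1]oct-2-en-8-ol, C8 configuration not defined | C=CC[C@@]12C=C(Br)[C@H](O[Si](C)(C)C(C)(C)C)[C@@](OC)(C1O)[C@H](c1ccc(O[Si](C)(C)C(C)(C)C)c(OC)c1)[C@H]2C
A1 | alternative 1 | cis-fused 2-allyl-7-Ar-5-(tert-butyldimethylsilyloxy)-4,4,6-trimethoxy-8-methylbicyclo[4.2.0]oct-2-en-1-ol | C=CCC1=CC(OC)(OC)[C@H](O[Si](C)(C)C(C)(C)C)[C@]2(OC)[C@H](c3ccc(O[Si](C)(C)C(C)(C)C)c(OC)c3)[C@@H](C)[C@]12O
A2 | alternative 1 | (1R,4S,5R,6S,7R)-1-allyl-4-(tert-butyldimethylsilyloxy)-6-Ar-3,5-dimethoxy-7-methylbicyclo[3.2.1]oct-2-en-8-one (bis-silyl ether of 21) | C=CC[C@@]12C=C(OC)[C@H](O[Si](C)(C)C(C)(C)C)[C@@](OC)(C1=O)[C@H](c1ccc(O[Si](C)(C)C(C)(C)C)c(OC)c1)[C@H]2C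
A3 | alternative 2 | 3a-allyl-2-Ar-5,7-dimethoxy-3-methyl-3,3a-dihydro-1-benzofuran-6(2H)-one, 2-aryl trans to 3-methyl, 3-methyl cis to 3a-allyl | C=CC[C@@]12C=C(OC)C(=O)C(OC)=C1O[C@H](c1ccc(O[Si](C)(C)C(C)(C)C)c(OC)c1)[C@H]2C
A4 | alternative 2 | 1-allyl-6-Ar-3,5-dimethoxy-7-methylbicyclo[3.2.1]oct-2-ene-4,8-dione | C=CC[C@@]12C=C(OC)C(=O)[C@@](OC)(C1=O)[C@H](c1ccc(O[Si](C)(C)C(C)(C)C)c(OC)c1)[C@H]2C
A5 | alternative 3 | 5-allyl-3-Ar-2-methoxy-4-methyl-2-[1-(tert-butyldimethylsilyloxy)-2-oxopropyl]cyclopentan-1-one, allyl-bearing carbon not defined | C=CCC1C(=O)[C@](OC)([C@@H](O[Si](C)(C)C(C)(C)C)C(C)=O)[C@H](c2ccc(O[Si](C)(C)C(C)(C)C)c(OC)c2)[C@H]1C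
A6 | alternative 3 | 1-allyl-4-(tert-butyldimethylsilyloxy)-6-Ar-5-methoxy-7-methylbicyclo[3.2.1]octane-3,8-dione | C=CC[C@@]12CC(=O)[C@H](O[Si](C)(C)C(C)(C)C)[C@@](OC)(C1=O)[C@H](c1ccc(O[Si](C)(C)C(C)(C)C)c(OC)c1)[C@H]2C
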